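**Two limits.** In the theta run, left-handed product exceeded right-handed product by a ratio of 1.56. I froze s, the selectivity factor: the ratio of the two rate constants, held constant along a run. With instant exchange, s equals that ratio. With no exchange, s is the ratio of the logarithms of the unreacted fractions, which gives 2.31. The excess under instant exchange, (s − 1)/(s + 1), therefore lies between 21.8% and the ceiling 39.5%.

| flask | left-handed substrate | right-handed substrate | partner | catalyst | remark | time |
|---|---|---|---|---|---|---|
| gamma | 0.12 M | 0.12 M | 0.36 M | 3 mM | run made earlier |  |
| delta | 0.12 M | 0.12 M | 0.36 M | 4.5 mM | run made earlier |  |
| theta | 0.24 M | 0.24 M | 0.36 M | 6 mM | run made earlier |  |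
| flask | 0.12 M | 0.12 M | 0.360 M | 6.0 mM |  | 3.0 min |

| run | time / min | left-handed product / % | right-handed product / % | left-handed substrate / % |
|---|---|---|---|---|
| gamma | 0.833 | 50 | 33 | 9 |
| gamma | 2.00 | 49 | 33 | 6 |
| gamma | 2.50 | 51 | 35 | 8 |
| gamma | 4.00 | 51 | 33 | 6 |
| delta | 0.250 | 45 | 29 | 7 |
| delta | 0.667 | 55 | 36 | 5 |
| delta | 1.50 | 52 | 38 | 4 |
| delta | 4.00 | 52 | 39 | 1 |
| theta | 0.250 | 39 | 25 | 17 |
| theta | 0.667 | 41 | 28 | 17 |
| theta | 1.50 | 43 | 26 | 14 |
| theta | 4.00 | 42 | 27 | 16 |

(standard deviation of a reading: 1.5 percentage points)

- catalyst is single-handed; left-handed substrate and right-handed substrate are mirror images of each other, charged as a racemate, each of them at the stated concentration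
- the numbers in the tables scatter by 1.5 percentage points (one standard deviation)
- an excess is below zero if the other one leads

* left-handed product and right-handed product together, in percent of the left-handed substrate and right-handed substrate charged together, at 3.0 min
* excess of left-handed product over right-handed product in the product at 3.0 min
* whether the exchange between left-handed substrate and right-handed substrate keeps pace with the reaction: how far the product's excess at 3.0 min gets from its value without exchange to its value with instant exchange (above 80% keeps pace, below 20% hardly takes part, else lags behind)

**This flask.** Unreacted substrate fell from 16.2% in gamma to 9.33% on delta's plateau. Continuing that geometrically, I expected 5.36% unreacted, a yield of 94.6%. Without exchange, left-handed product cannot pass its own charge, so the excess would be at most 5.66%; with left-handed product leading it would stay above zero, so the lower end of my bracket lay between those two values. Excess fell from 20.0% in gamma to 16.9% in delta, so delta's reading is my upper bound. Setting the no-exchange excess at zero and the instant value at 21.8% gives the largest share these limits allow, so the share of the way stays under 77.5%, and I expected the exchange to lag, with delta's own share at least 22.6%.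

**The forecast.** It gave 94%, 14% and lags behind, with a share “falling as catalyst rises relative to substrate”; its excess lies below delta's reading and above my no-exchange cap.

**The flask.** It gave 95.8%, an excess of 15.5% and lags behind, at 38% of the way, with the excess under the ceiling.

    partner + catalyst + left-handed substrate → catalyst + left-handed product (k = 190 /M²/s)
    partner + catalyst + right-handed substrate → catalyst + right-handed product (k = 94.8 /M²/s)
    left-handed substrate ⇌ right-handed substrate (k = 0.0331 /s)
    catalyst ⇌ dormant form (K = 2.82, k = 0.0219 /s)
    partner → decomposed reagent (k = 0.0211 /s)

**Two clocks.** In the flask, the right-handed step had done half its turnover by 0.0589 min, while the exchange alone has a relaxation half-life of 0.175 min, 2.97 times longer. By 0.300 min the left-handed step had 90% of its turnover behind it. The neighbour flask charged with 0.090 M of partner reached an excess of 29.4%, under the ceiling but above 21.8%, which puts s at 1.83 or more.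

The data were computed with made-up constants.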